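**Plan**

1. Retrosynthesis: the CH2 bridge between ring A and ring B is cut first (Mannich-type methylene link), then the C3–CO bond of the ring C butyryl group, then ring C itself across C5–C6, C3–C4 and C1–C6 into a 3-alkoxy-4-(arylmethyl)cyclobutenone and 1-siloxypropyne, and last the cyclobutenone into an arylpropanoyl ketene and tert-butoxyethyne.
2. Enabling feature: ring C carries oxygen on C2, C4 and C6 and carbon on C1 (bridge CH2), C3 (acyl) and C5 (CH3), and only the C6 oxygen is methylated; a 3-alkoxycyclobutenone and a siloxyalkyne deliver exactly this alternation, with C6 emerging as the one free phenol.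
3. Forward order: ring B is made first (phloroglucinol, dihydrocoumarin, butyrylation, ring-opening with benzylation), its ketene gives the four-membered ring, and the benzannulation closes ring C on the bridge carbon already bonded to ring B. Ring C is then methylated, unmasked and butyrylated, ring B is debenzylated, and the separately made ring A triketone is joined last.
4. Protecting groups: ring B as benzyl ethers (hydrogenolysis), C2–O as tert-butyl ether (acid), C4–O as triisopropylsilyl ether (fluoride). An ethyl ether at C2 is avoided because, once C4–OH chelates the C3 ketone, a second ortho ether cannot be cleaved selectively beside the hindered C6 methyl ether.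
5. Stereochemistry: the target has no stereocentre; the one stereocentre of the racemic cyclobutenone disappears on aromatisation.

Key step: step 9

Remark: ring C locants used throughout are C1 (bridge carbon), C2 (OH), C3 (butyryl), C4 (OH), C5 (CH3), C6 (OCH3); ring A is drawn in the enol tautomer of the target SMILES, one of several.

**Step 1**
Reactants: 1 phloroglucinol; 2 acrylic acid
Product: 3 5,7-dihydroxychroman-2-one
Conditions: Amberlyst-15 (polystyrene sulfonic acid resin), toluene, reflux, Dean–Stark
Reagents that add atoms: none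
Why: Acid-catalysed Friedel–Crafts hydroarylation of the acrylic acid by the electron-rich triol, followed by lactonisation, is the standard resin-catalysed route from polyhydroxybenzenes to dihydrocoumarins.

**Step 2**
Reactants: 3 5,7-dihydroxychroman-2-one
Product: 4 8-butanoyl-5,7-dihydroxychroman-2-one
Conditions: PrCOCl, AlCl3, PhNO2, rt to 50 °C
Reagents that add atoms: butanoyl chloride, CCCC(Cl)=O
Why: Friedel–Crafts acylation of the phloroglucinol-type ring should stop after one acyl group because the ketone deactivates the ring, and attack at either free ring position leads after the lactone opening of step 3 to the same propanoate, so the regiochemistry is inconsequential.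

**Step 3**
Reactants: 4 8-butanoyl-5,7-dihydroxychroman-2-one
Product: 6 methyl 3-[2,4,6-tris(benzyloxy)-3-butanoylphenyl]propanoate, via trihydroxy methyl ester 5 (not isolated)
Conditions: K2CO3, MeOH, rt; concentrate; BnBr, K2CO3, n-Bu4NI (cat.), DMF, 60 °C
Reagents that add atoms: methanol, CO; benzyl bromide, BrCc1ccccc1
Why: Base methanolysis of the aryl lactone frees the third phenoxide, and Williamson benzylation of all three phenoxides then locks the ring-opened form (the chelated ortho-hydroxyl reacts on warming in DMF).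

**Step 4**
Reactants: 6 methyl 3-[2,4,6-tris(benzyloxy)-3-butanoylphenyl]propanoate
Product: 7 3-[2,4,6-tris(benzyloxy)-3-butanoylphenyl]propanoic acid
Conditions: LiOH, THF–MeOH–H2O, rt; then 1 M HCl
Reagents that add atoms: lithium hydroxide, [Li+].[OH-]
Why: Ester saponification of an unhindered methyl ester leaves the benzyl ethers and the hindered aryl ketone untouched.

**Step 5**
Reactants: 7 3-[2,4,6-tris(benzyloxy)-3-butanoylphenyl]propanoic acid
Product: 8 3-[2,4,6-tris(benzyloxy)-3-butanoylphenyl]propanoyl chloride
Conditions: (COCl)2, DMF (cat.), CH2Cl2, 0 °C to rt; used crude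
Reagents that add atoms: oxalyl chloride, ClC(=O)C(Cl)=O
Why: Acid chloride formation under chloroiminium catalysis is mild enough for benzyl ethers, and both ring positions ortho to the side chain are blocked, so no indanone can form.

**Step 6**
Reactants: 9 potassium tert-butoxide
Product: 12 tert-butoxyethyne, via dichlorovinyl ether 10 (not isolated), via lithium tert-butoxyacetylide 11 (not isolated)
Conditions: Cl2C=CHCl, THF, −78 °C to rt; n-BuLi (2.3 equiv), −78 to −40 °C; MeOH, −78 °C; cold distillation, stored at −20 °C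
Reagents that add atoms: trichloroethylene, ClC=C(Cl)Cl
Why: The alkoxide adds to dichloroacetylene formed in situ, and n-BuLi then effects dehydrochlorination and chlorine–lithium exchange to the alkoxyacetylide, which is protonated; this is the standard dichlorovinyl ether route to ynol ethers.

**Step 7**
Reactants: 8 3-[2,4,6-tris(benzyloxy)-3-butanoylphenyl]propanoyl chloride; 12 tert-butoxyethyne
Product: 14 racemic 3-tert-butoxy-4-{[2,4,6-tris(benzyloxy)-3-butanoylphenyl]methyl}cyclobut-2-en-1-one, via aldoketene 13 (not isolated)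
Conditions: Et3N, CH2Cl2, 0 °C to rt, slow addition of 8 to 12 (3 equiv); chromatography on Et3N-deactivated silica
Reagents that add atoms: none
Why: Dehydrochlorination gives the aldoketene, which should undergo the regioselective thermal [2+2] ketene–ynol ether cycloaddition (nucleophilic CH terminus of the ynol ether to the ketene carbonyl carbon) faster than it dimerises because the ynol ether is in excess; the new stereocentre at C4 is formed racemic and is later lost.

**Step 8**
Reactants: 15 ethyl acetate
Product: 18 triisopropyl(prop-1-yn-1-yloxy)silane, via 1,1-dibromoacetone lithium enolate 16 (not isolated), via lithium propynolate 17 (not isolated)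
Conditions: CH2Br2, LiTMP (lithium 2,2,6,6-tetramethylpiperidide), THF, −78 °C; n-BuLi, −78 °C to rt; TIPSCl, −78 °C to rt
Reagents that add atoms: dibromomethane, BrCBr; chlorotriisopropylsilane, CC(C)[Si](Cl)(C(C)C)C(C)C
Why: Kowalski ester homologation, in which the dibromomethyllithium adduct collapses to the dibromoketone enolate, bromine–lithium exchange triggers a carbenoid 1,2-shift to the ynolate, and the bulky chlorosilane silylates it on oxygen.

**Step 9**
Reactants: 14 racemic 3-tert-butoxy-4-{[2,4,6-tris(benzyloxy)-3-butanoylphenyl]methyl}cyclobut-2-en-1-one; 18 triisopropyl(prop-1-yn-1-yloxy)silane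
Product: 23 1-[2,4,6-tris(benzyloxy)-3-{[6-tert-butoxy-2-hydroxy-3-methyl-4-(triisopropylsilyloxy)phenyl]methyl}phenyl]butan-1-one, via vinylketene 19 (not isolated), via vinylcyclobutenone 20 (not isolated), via dienylketene 21 (not isolated), via cyclohexadienone 22 (not isolated)
Conditions: 18 (2 equiv), degassed toluene, 80 °C then 110 °C, base-washed sealed tube
Reagents that add atoms: none
Why: Heating opens 14 by 4π electrocyclic cleavage of its C1–C4 bond to vinylketene 19, whose ketene C=C adds 18 in a [2+2] cycloaddition that joins the methyl-bearing alkyne carbon to the ketene carbonyl carbon (C5–C6 of ring C) and the silyloxy carbon to the ketene α-carbon (C3–C4). Vinylcyclobutenone 20 reopens (4π) to dienylketene 21, and its 6π disrotatory electrocyclisation forms C1–C6, closing ring C as a six-membered carbocycle on the carbon that already carries the ring B methylene; tautomerisation of cyclohexadienone 22 gives the phenol. This is the Danheiser benzannulation of a cyclobutenone with a siloxyalkyne, the established route to resorcinol monosilyl ethers. No stereocentre results, since the racemic C4 of 14 and the transient sp3 centres of 20 and 22 all become aromatic carbons. The only selectivity needed is the regiochemistry of the ketene–alkyne [2+2], secured by the polarisation of the siloxyalkyne (oxygen makes the methyl-bearing carbon nucleophilic), while reversible ring opening funnels the material into the one dienylketene geometry able to cyclise. The single free phenol is the C6 oxygen that must be methylated, with C2 and C4 masked as tert-butyl and silyl ethers.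

**Step 10**
Reactants: 23 1-[2,4,6-tris(benzyloxy)-3-{[6-tert-butoxy-2-hydroxy-3-methyl-4-(triisopropylsilyloxy)phenyl]methyl}phenyl]butan-1-one
Product: 24 1-[2,4,6-tris(benzyloxy)-3-{[6-tert-butoxy-2-methoxy-3-methyl-4-(triisopropylsilyloxy)phenyl]methyl}phenyl]butan-1-one
Conditions: MeI, K2CO3, acetone, 50 °C
Reagents that add atoms: iodomethane, CI
Why: Williamson methylation of the only free phenol fixes the C6 methyl ether, and carbonate in acetone should leave the aryl silyl ether and the ketone α-position alone.

**Step 11**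
Reactants: 24 1-[2,4,6-tris(benzyloxy)-3-{[6-tert-butoxy-2-methoxy-3-methyl-4-(triisopropylsilyloxy)phenyl]methyl}phenyl]butan-1-one
Product: 26 1-[2,4,6-tris(benzyloxy)-3-[(4,6-dihydroxy-2-methoxy-3-methylphenyl)methyl]phenyl]butan-1-one, via tert-butoxy phenol 25 (not isolated)
Conditions: TBAF, THF, 0 °C; then TFA–CH2Cl2 (1:4), 0 °C
Reagents that add atoms: none
Why: Fluoride desilylation followed by acid cleavage of the aryl tert-butyl ether (loss of the tert-butyl cation as isobutene) frees C4–OH and C2–OH under conditions that should spare methyl and benzyl ethers.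

**Step 12**
Reactants: 26 1-[2,4,6-tris(benzyloxy)-3-[(4,6-dihydroxy-2-methoxy-3-methylphenyl)methyl]phenyl]butan-1-one
Product: 27 1-[2,4,6-tris(benzyloxy)-3-[(5-butanoyl-4,6-dihydroxy-2-methoxy-3-methylphenyl)methyl]phenyl]butan-1-one
Conditions: (PrCO)2O, BF3·OEt2, CH2Cl2, 0 °C to rt; aq. NaOAc–MeOH work-up
Reagents that add atoms: butanoic anhydride, CCCC(=O)OC(=O)CCC
Why: Friedel–Crafts acylation at C3, the only free position of ring C, which is activated by two ortho hydroxyls and the para methoxyl and so should react at low temperature, while ring B is deactivated by its ketone and its benzyl ethers should survive the mild Lewis acid.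

**Step 13**
Reactants: 27 1-[2,4,6-tris(benzyloxy)-3-[(5-butanoyl-4,6-dihydroxy-2-methoxy-3-methylphenyl)methyl]phenyl]butan-1-one
Product: 28 1-(3-{[3-butanoyl-2,4,6-trihydroxyphenyl]methyl}-2,6-dihydroxy-4-methoxy-5-methylphenyl)butan-1-one
Conditions: H2 (1 atm), 10% Pd/C, EtOAc–MeOH, rt
Reagents that add atoms: none
Why: Hydrogenolysis of the three benzyl ethers is neutral, and the chelated aryl ketones and the diarylmethane bridge are not expected to be reduced at room temperature and atmospheric pressure.

**Step 14**
Reactants: 1 phloroglucinol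
Product: 29 1-(2,4,6-trihydroxyphenyl)butan-1-one
Conditions: PrCOCl, AlCl3, PhNO2–CH2Cl2, 0 °C to rt
Reagents that add atoms: butanoyl chloride, CCCC(Cl)=O
Why: Friedel–Crafts monoacylation of phloroglucinol is a standard preparation of acylphloroglucinols, the first ketone slowing a second acylation.

**Step 15**
Reactants: 29 1-(2,4,6-trihydroxyphenyl)butan-1-one
Product: 31 2-butanoyl-3,5-dihydroxy-4,4-dimethylcyclohexa-2,5-dien-1-one (butyrylfilicinic acid), via methylphlorbutyrophenone 30 (not isolated)
Conditions: MeI (2.2 equiv), NaOMe, MeOH, 0 °C to rt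
Reagents that add atoms: iodomethane, CI
Why: Dearomatising C-methylation of the acylphloroglucinol polyanion, in which the second methyl group enters preferentially at the already methylated carbon and the resulting acidic triketone resists further alkylation, is the classical route to acylfilicinic acids.

**Step 16**
Reactants: 31 2-butanoyl-3,5-dihydroxy-4,4-dimethylcyclohexa-2,5-dien-1-one
Product: 32 2-butanoyl-6-[(dimethylamino)methyl]-3,5-dihydroxy-4,4-dimethylcyclohexa-2,5-dien-1-one
Conditions: CH2=NMe2+ I− (Eschenmoser's salt), Et3N, CH2Cl2, 0 °C to rt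
Reagents that add atoms: N,N-dimethylmethyleneiminium iodide, C=[N+](C)C.[I-]
Why: Mannich aminomethylation with a preformed iminium salt at the only enolic CH of the triketone avoids free formaldehyde and therefore the symmetrical methylene-bridged dimer.

**Step 17**
Reactants: 32 2-butanoyl-6-[(dimethylamino)methyl]-3,5-dihydroxy-4,4-dimethylcyclohexa-2,5-dien-1-one; 28 1-(3-{[3-butanoyl-2,4,6-trihydroxyphenyl]methyl}-2,6-dihydroxy-4-methoxy-5-methylphenyl)butan-1-one
Product: 34 2-butanoyl-6-[(3-butanoyl-5-{[3-butanoyl-2,4-dihydroxy-6-methoxy-5-methylphenyl]methyl}-2,4,6-trihydroxyphenyl)methyl]-3,5-dihydroxy-4,4-dimethylcyclohexa-2,5-dien-1-one (target), via methylene triketone 33 (not isolated)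
Conditions: 1,4-dioxane, 80 °C, argon
Reagents that add atoms: none
Why: Thermal loss of dimethylamine from the Mannich base gives a 2-methylene-1,3-dione (a vinylogous quinone methide), which the only free nuclear position of 28, on ring B, should trap by Friedel–Crafts-type conjugate addition under near-neutral conditions that disfavour methylene exchange.

**Compound list**

1 | phloroglucinol | Oc1cc(O)cc(O)c1 | starting material
2 | acrylic acid | C=CC(=O)O | starting material
3 | 5,7-dihydroxychroman-2-one | O=C1CCc2c(O)cc(O)cc2O1 | intermediate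
4 | 8-butanoyl-5,7-dihydroxychroman-2-one | O=C1CCc2c(O)cc(O)c(C(=O)CCC)c2O1 | intermediate
5 | methyl 3-(3-butanoyl-2,4,6-trihydroxyphenyl)propanoate (present as potassium phenoxide) | COC(=O)CCc1c(O)cc(O)c(C(=O)CCC)c1O | intermediate
6 | methyl 3-[2,4,6-tris(benzyloxy)-3-butanoylphenyl]propanoate | COC(=O)CCc1c(OCc2ccccc2)cc(OCc2ccccc2)c(C(=O)CCC)c1OCc1ccccc1 | intermediate
7 | 3-[2,4,6-tris(benzyloxy)-3-butanoylphenyl]propanoic acid | OC(=O)CCc1c(OCc2ccccc2)cc(OCc2ccccc2)c(C(=O)CCC)c1OCc1ccccc1 | intermediate
8 | 3-[2,4,6-tris(benzyloxy)-3-butanoylphenyl]propanoyl chloride | ClC(=O)CCc1c(OCc2ccccc2)cc(OCc2ccccc2)c(C(=O)CCC)c1OCc1ccccc1 | intermediate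
9 | potassium tert-butoxide | CC(C)(C)[O-].[K+] | starting material
10 | (E)-1-tert-butoxy-1,2-dichloroethene | CC(C)(C)O/C(Cl)=C\Cl | intermediate
11 | lithium tert-butoxyacetylide | CC(C)(C)OC#C[Li] | intermediate
12 | tert-butoxyethyne | CC(C)(C)OC#C | intermediate
13 | 3-[2,4,6-tris(benzyloxy)-3-butanoylphenyl]prop-1-en-1-one (aldoketene) | O=C=CCc1c(OCc2ccccc2)cc(OCc2ccccc2)c(C(=O)CCC)c1OCc1ccccc1 | intermediate
14 | racemic 3-tert-butoxy-4-{[2,4,6-tris(benzyloxy)-3-butanoylphenyl]methyl}cyclobut-2-en-1-one | CC(C)(C)OC1=CC(=O)C1Cc1c(OCc2ccccc2)cc(OCc2ccccc2)c(C(=O)CCC)c1OCc1ccccc1 | intermediate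
15 | ethyl acetate | CCOC(C)=O | starting material
16 | lithium enolate of 1,1-dibromopropan-2-one | CC([O-])=C(Br)Br.[Li+] | intermediate
17 | lithium prop-1-yn-1-olate | CC#C[O-].[Li+] | intermediate
18 | triisopropyl(prop-1-yn-1-yloxy)silane | CC#CO[Si](C(C)C)(C(C)C)C(C)C | intermediate
19 | 3-tert-butoxy-5-[2,4,6-tris(benzyloxy)-3-butanoylphenyl]penta-1,3-dien-1-one, arylmethyl group trans to the ketene arm | O=C=C/C(OC(C)(C)C)=C/Cc1c(OCc2ccccc2)cc(OCc2ccccc2)c(C(=O)CCC)c1OCc1ccccc1 | intermediate
20 | racemic 4-{1-tert-butoxy-3-[2,4,6-tris(benzyloxy)-3-butanoylphenyl]prop-1-enyl}-2-methyl-3-(triisopropylsilyloxy)cyclobut-2-en-1-one | O=C1C(C)=C(O[Si](C(C)C)(C(C)C)C(C)C)C1/C(OC(C)(C)C)=C/Cc1c(OCc2ccccc2)cc(OCc2ccccc2)c(C(=O)CCC)c1OCc1ccccc1 | intermediate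
21 | 5-tert-butoxy-2-methyl-3-(triisopropylsilyloxy)-7-[2,4,6-tris(benzyloxy)-3-butanoylphenyl]hepta-1,3,5-trien-1-one, C2 and C5 cis across C3=C4 | O=C=C(C)/C(O[Si](C(C)C)(C(C)C)C(C)C)=C\C(OC(C)(C)C)=C\Cc1c(OCc2ccccc2)cc(OCc2ccccc2)c(C(=O)CCC)c1OCc1ccccc1 | intermediate
22 | racemic 5-tert-butoxy-2-methyl-3-(triisopropylsilyloxy)-6-{[2,4,6-tris(benzyloxy)-3-butanoylphenyl]methyl}cyclohexa-2,4-dien-1-one | O=C1C(C)=C(O[Si](C(C)C)(C(C)C)C(C)C)C=C(OC(C)(C)C)C1Cc1c(OCc2ccccc2)cc(OCc2ccccc2)c(C(=O)CCC)c1OCc1ccccc1 | intermediate
23 | 1-[2,4,6-tris(benzyloxy)-3-{[6-tert-butoxy-2-hydroxy-3-methyl-4-(triisopropylsilyloxy)phenyl]methyl}phenyl]butan-1-one | Cc1c(O)c(Cc2c(OCc3ccccc3)cc(OCc3ccccc3)c(C(=O)CCC)c2OCc2ccccc2)c(OC(C)(C)C)cc1O[Si](C(C)C)(C(C)C)C(C)C | intermediate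
24 | 1-[2,4,6-tris(benzyloxy)-3-{[6-tert-butoxy-2-methoxy-3-methyl-4-(triisopropylsilyloxy)phenyl]methyl}phenyl]butan-1-one | Cc1c(OC)c(Cc2c(OCc3ccccc3)cc(OCc3ccccc3)c(C(=O)CCC)c2OCc2ccccc2)c(OC(C)(C)C)cc1O[Si](C(C)C)(C(C)C)C(C)C | intermediate
25 | 1-[2,4,6-tris(benzyloxy)-3-[(6-tert-butoxy-4-hydroxy-2-methoxy-3-methylphenyl)methyl]phenyl]butan-1-one | Cc1c(OC)c(Cc2c(OCc3ccccc3)cc(OCc3ccccc3)c(C(=O)CCC)c2OCc2ccccc2)c(OC(C)(C)C)cc1O | intermediate
26 | 1-[2,4,6-tris(benzyloxy)-3-[(4,6-dihydroxy-2-methoxy-3-methylphenyl)methyl]phenyl]butan-1-one | Cc1c(OC)c(Cc2c(OCc3ccccc3)cc(OCc3ccccc3)c(C(=O)CCC)c2OCc2ccccc2)c(O)cc1O | intermediate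
27 | 1-[2,4,6-tris(benzyloxy)-3-[(5-butanoyl-4,6-dihydroxy-2-methoxy-3-methylphenyl)methyl]phenyl]butan-1-one | Cc1c(OC)c(Cc2c(OCc3ccccc3)cc(OCc3ccccc3)c(C(=O)CCC)c2OCc2ccccc2)c(O)c(C(=O)CCC)c1O | intermediate
28 | 1-(3-{[3-butanoyl-2,4,6-trihydroxyphenyl]methyl}-2,6-dihydroxy-4-methoxy-5-methylphenyl)butan-1-one | Cc1c(OC)c(Cc2c(O)cc(O)c(C(=O)CCC)c2O)c(O)c(C(=O)CCC)c1O | intermediate
29 | 1-(2,4,6-trihydroxyphenyl)butan-1-one | CCCC(=O)c1c(O)cc(O)cc1O | intermediate
30 | 1-(2,4,6-trihydroxy-3-methylphenyl)butan-1-one | CCCC(=O)c1c(O)cc(O)c(C)c1O | intermediate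
31 | 2-butanoyl-3,5-dihydroxy-4,4-dimethylcyclohexa-2,5-dien-1-one (butyrylfilicinic acid) | CCCC(=O)C1=C(O)C(C)(C)C(O)=CC1=O | intermediate
32 | 2-butanoyl-6-[(dimethylamino)methyl]-3,5-dihydroxy-4,4-dimethylcyclohexa-2,5-dien-1-one | CCCC(=O)C1=C(O)C(C)(C)C(O)=C(CN(C)C)C1=O | intermediate
33 | 2-butanoyl-3-hydroxy-4,4-dimethyl-6-methylidenecyclohex-2-ene-1,5-dione | CCCC(=O)C1=C(O)C(C)(C)C(=O)C(=C)C1=O | intermediate
34 | 2-butanoyl-6-[(3-butanoyl-5-{[3-butanoyl-2,4-dihydroxy-6-methoxy-5-methylphenyl]methyl}-2,4,6-trihydroxyphenyl)methyl]-3,5-dihydroxy-4,4-dimethylcyclohexa-2,5-dien-1-one | CCCC(=O)C1=C(O)C(C)(C)C(O)=C(Cc2c(O)c(Cc3c(O)c(C(=O)CCC)c(O)c(C)c3OC)c(O)c(C(=O)CCC)c2O)C1=O | target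

**Step count**

Total: 17 steps. Longest linear sequence: 12 steps (steps 1, 2, 3, 4, 5, 7, 9, 10, 11, 12, 13, 17, from phloroglucinol).

**Steps most likely to fail, with fallbacks**

Step 9. The cascade may be diverted by acid-induced loss of the tert-butyl group from the alkoxycyclobutenone, by stalling at the vinylcyclobutenone stage, or by acylation of the product phenol by the vinylketene. The fallback abandons the annulation and takes ring C from a ready-made arene, making the ring B–ring C bridge by Mannich chemistry. It sets out from 29 and comes back at 28. Commercial 2-methylphloroglucinol F1 would be butyrylated (PrCOCl, AlCl3) to the methylphlorbutyrophenone that is compound 30, here isolated. Its non-chelated hydroxyl para to the ketone would be methylated selectively (Me2SO4, one equivalent, K2CO3, acetone) to aspidinol F2. Eschenmoser's salt would then give the aspidinol Mannich base F3, and heating F3 with an excess of 29 in dioxane should alkylate one of the two equivalent free positions of 29 with loss of dimethylamine, giving 28 directly.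

Step 12. The Lewis acid may cause cleavage or C-migration of benzyl groups, or O-acylation without subsequent transfer to carbon. The fallback replaces the acyl cation by a nitrile electrophile (Houben–Hoesch reaction), which attacks only very electron-rich rings and uses no strong Lewis acid. It sets out from 26 and comes back at 27. Treatment of 26 with butanenitrile, ZnCl2 and dry HCl in diethyl ether at 0 °C should precipitate the ring C ketiminium chloride F4, and warm water should hydrolyse F4 to 27.

Step 17. Retro-Mannich release of the methylene unit and amine-promoted methylene exchange may scramble the bridge and give symmetrical methylene-bridged by-products. The fallback reverses the roles of the partners so that the electrophile is an aryl quinone methide on ring B and the acidic triketone is the nucleophile. It sets out from 28 and comes back at 34. Compound 28 would be aminomethylated at its only free nuclear position with Eschenmoser's salt to the ring B Mannich base F5, and heating F5 with 31 in dioxane should give 34 with loss of dimethylamine.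

**Further compounds**

F1 | step 9 | 2-methylphloroglucinol (2-methylbenzene-1,3,5-triol) | Cc1c(O)cc(O)cc1O
F2 | step 9 | aspidinol, 1-(2,6-dihydroxy-4-methoxy-3-methylphenyl)butan-1-one | CCCC(=O)c1c(O)cc(OC)c(C)c1O
F3 | step 9 | 1-{3-[(dimethylamino)methyl]-2,6-dihydroxy-4-methoxy-5-methylphenyl}butan-1-one | CCCC(=O)c1c(O)c(CN(C)C)c(OC)c(C)c1O
F4 | step 12 | 1-[2,4-dihydroxy-6-methoxy-5-methyl-3-{[2,4,6-tris(benzyloxy)-3-butanoylphenyl]methyl}phenyl]butan-1-iminium chloride | Cc1c(OC)c(Cc2c(OCc3ccccc3)cc(OCc3ccccc3)c(C(=O)CCC)c2OCc2ccccc2)c(O)c(C(=[NH2+])CCC)c1O.[Cl-]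
F5 | step 17 | 1-(3-{[3-butanoyl-5-[(dimethylamino)methyl]-2,4,6-trihydroxyphenyl]methyl}-2,6-dihydroxy-4-methoxy-5-methylphenyl)butan-1-one | Cc1c(OC)c(Cc2c(O)c(CN(C)C)c(O)c(C(=O)CCC)c2O)c(O)c(C(=O)CCC)c1O
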